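(All runs stem from a simulated flask with made-up constants, noise included.)

In the stirred vessel the new flasks differed in which reagent, if any, was fed and how quickly.

| flask | starting material | partner | protic impurity | remark | time |
|---|---|---|---|---|---|
| eta | 0.30 M | 0.30 M | 0.060 M | run made earlier |  |
| epsilon | 0.42 M | 0.30 M | 0.060 M | run made earlier |  |
| alpha | 0.66 M | 0.30 M | 0.060 M | run made earlier |  |
| gamma | 0.30 M | 0.30 M | 0.090 M | run made earlier |  |
| elm | 0.30 M (fed, over 80 s) | 0.300 M | 0.0600 M | all else is in the flask from the start; the feed brings no volume worth counting | 3.0 min |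
| birch | 0.30 M | 0.300 M (fed, over 20 s) | 0.0600 M | all else is in the flask from the start; the feed brings no volume worth counting | 3.0 min |
| alder | 0.30 M | 0.300 M | 0.0600 M | everything together at the start | 3.0 min |
| maple | 0.30 M | 0.300 M (fed, over 80 s) | 0.0600 M | all else is in the flask from the start; the feed brings no volume worth counting | 3.0 min |

| run | time / min | target / % | side product / % |
|---|---|---|---|
| eta | 0.667 | 2.6 | 31.9 |
| eta | 1.33 | 9.8 | 45.3 |
| eta | 2.00 | 13.4 | 48.6 |
| eta | 2.50 | 17.4 | 50.6 |
| eta | 3.00 | 22.2 | 52.2 |
| epsilon | 0.250 | 0.4 | 17.8 |
| epsilon | 0.833 | 4.7 | 34.0 |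
| epsilon | 1.33 | 10.5 | 40.8 |
| epsilon | 2.00 | 15.9 | 44.2 |
| epsilon | 3.00 | 21.6 | 47.4 |
| alpha | 0.250 | 0.3 | 15.6 |
| alpha | 0.417 | 3.1 | 22.1 |
| alpha | 0.833 | 4.1 | 30.5 |
| alpha | 1.50 | 11.1 | 34.9 |
| alpha | 3.00 | 24.0 | 37.3 |
| gamma | 0.250 | 0 | 16.9 |
| gamma | 0.417 | 1.1 | 24.6 |
| gamma | 0.833 | 4.9 | 36.3 |
| gamma | 1.50 | 11.4 | 45.9 |
| gamma | 3.00 | 22.7 | 50.2 |

(readings scatter by 1 percentage point)

- a reading or a percentage of target counts all its forms, free or not

1. the best flask by share of target in target plus side product; "all alike" if 1.5 percentage points covers them all (elm / birch / alder / maple / all alike)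
2. share of target in target plus side product at the end, elm
3. share of target in target plus side product at the end, birch
4. share of target in target plus side product at the end, alder
5. share of target in target plus side product at the end, maple

I began with the alpha run, which held 0.66 M of starting material against 0.30 M of partner. Its first side-product reading, 15.6 % at 0.250 min, gave through the second-order law a rate constant of 2.79 /M/min, a reading with its scatter.

But the partner balance says that a steady feed into a flask without partner holds less than the fed amount, so mean partner over that feed stays below 0.150 M. So I defined the feed exposure as rate constant times that ceiling times feed time, a pseudo-first-order exponent on starting material 0.557.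

For maple it gave, counting the feed and nothing after it, and no other loss of starting material, 42.7 % side product. With target held at the eta run's 22.2 %, my own share for maple was 34.2 %, against 29.8 % in the eta run.

The forecast chose maple at 36 %, above my figure, with 30 % for alder, 31.5 % for birch and 25 % for elm: “Slow partner feed keeps partner low and starting material available”.

The flasks gave 26.1 % in elm, 32.0 % in birch, 29.0 % in alder and 40.6 % in maple, so maple stood highest.

    starting material → intermediate A (k = 0.00556 /s)
    starting material + partner → side product (k = 0.0505 /M/s)
    intermediate A ⇌ intermediate B (K = 0.117, k = 0.0814 /s)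
    intermediate A → target (k = 0.0113 /s)
    partner + protic impurity → quenched reagent (k = 0.0468 /M/s)
    starting material + target ⇌ idle adduct, settled at all times (K = 39.5 /M)

In maple, side product stood at 40.1 % after 3.00 min against the 42.7 % I had reckoned for the feed, and mean partner over the feed was 0.110 M, lower than the ceiling. The neighbouring flask was maple with 0.075 M of partner. The same reckoning gave an exposure of 0.139, hence 13.0 % side product. The flask held 12.5 % side product, with 32.0 % of its partner left, and its share was 72.1 %.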